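Ring A of the target is a benzene ring with oxygens para to each other at C5 and C8, OMe at C7 and H at C6, fused to the pyranone through C4a–C8a. The plan cuts C5–C6, C7–C8 and C8–C8a. A chromium methoxycarbene on pyranone C3 (future C4a), methoxyacetylene and one CO ligand are merged in a Dötz-type benzannulation that uses the pyranone C2=C3 bond (future C8a=C4a) as the alkenyl unit. One operation should thus close ring A and deliver C5–OMe and C8–OH already differentiated. The precursor is the pentacarbonylchromium methoxycarbene of a 5-methoxy-6-aryl-4-pyranone, reached through its 3-carboxylic acid chloride and pentacarbonylchromate dianion; peri-selective O-demethylation finishes the synthesis.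

Key step: step 7

Remarks on the chemistry:
- The target has no stereocentre; it is achiral and is made as drawn.
- Numbering: the monocyclic pyranones are numbered as in their names (ring CH = C2, carboxyl or carbene carbon on C3, OMe on C5, aryl on C6). Flavone numbering is used from compound 15 on.
- The carbene precursor 11 and the annulation product 16 were checked atom by atom against the target and are used unchanged. A furan (Achmatowicz) entry to the pyranone was not adopted, because an Achmatowicz pyranone lies one oxidation stage below a 3-hydroxy-4-pyranone. Halogenation followed by halogen–lithium exchange is held in reserve only, because the trimethoxyphenyl ring competes for the halogen and a 3-metalated 4-pyranone can expel its ring oxygen. The carbene carbon is instead carried in as an ester during pyranone assembly.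

Step 1
Reactants: 1 methyl 4-methoxy-3-oxobutanoate
Product: 2 methyl 2-[(dimethylamino)methylidene]-4-methoxy-3-oxobutanoate
Conditions: DMF-DMA (1.1 equiv), toluene, rt → 50 °C
Reagents that add atoms: N,N-dimethylformamide dimethyl acetal, COC(OC)N(C)C
Why: Amide-acetal condensation at the doubly activated C2 methylene of the β-keto ester (enaminone formation) should give the push–pull enaminone and leave the CH2OMe group as the only enolisable site.

Step 2
Reactants: 2 methyl 2-[(dimethylamino)methylidene]-4-methoxy-3-oxobutanoate; 3 2,3,4-trimethoxybenzoyl chloride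
Product: 5 methyl 5-methoxy-4-oxo-6-(2,3,4-trimethoxyphenyl)-4H-pyran-3-carboxylate, via acylated enaminone 4 (not isolated)
Conditions: LiHMDS (2.2 equiv) added to 2 + 3, THF, −78 °C; then 3 M aq. HCl, rt
Reagents that add atoms: none
Why: Deprotonation at the methoxymethyl carbon and in situ Claisen-type C-acylation should give triketone 4, whose aryl-ketone enol oxygen adds to the aminomethylidene carbon under acid and expels dimethylamine to close the ring, the established enaminone acylation–cyclisation route to 4-oxo-4H-pyran-3-carboxylates.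

Step 3
Reactants: 5 methyl 5-methoxy-4-oxo-6-(2,3,4-trimethoxyphenyl)-4H-pyran-3-carboxylate
Product: 6 5-methoxy-4-oxo-6-(2,3,4-trimethoxyphenyl)-4H-pyran-3-carboxylic acid
Conditions: 6 M aq. HCl/AcOH (1:1), 80 °C
Reagents that add atoms: water, O
Why: Acid-catalysed ester hydrolysis is chosen because hydroxide would add to the ring CH of the pyranone and open it, whereas the aryl and enol methyl ethers should be inert to aqueous HCl at this temperature.

Step 4
Reactants: 6 5-methoxy-4-oxo-6-(2,3,4-trimethoxyphenyl)-4H-pyran-3-carboxylic acid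
Product: 7 5-methoxy-4-oxo-6-(2,3,4-trimethoxyphenyl)-4H-pyran-3-carbonyl chloride
Conditions: (COCl)2 (1.5 equiv), DMF (cat.), CH2Cl2, 0 °C → rt; evaporate, use crude
Reagents that add atoms: oxalyl chloride, O=C(Cl)C(=O)Cl
Why: Vilsmeier-catalysed acyl chloride formation is mild enough for the pyranone and the aryl ethers, as in the preparation of chromone-3-carbonyl chlorides.

Step 5
Reactants: 7 5-methoxy-4-oxo-6-(2,3,4-trimethoxyphenyl)-4H-pyran-3-carbonyl chloride; 8 chromium hexacarbonyl
Product: 11 pentacarbonyl{methoxy[5-methoxy-4-oxo-6-(2,3,4-trimethoxyphenyl)-4H-pyran-3-yl]methylidene}chromium, via disodium pentacarbonylchromate 9 (not isolated), via sodium acylchromate 10 (not isolated)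
Conditions: 8, sodium naphthalenide (2.1 equiv, THF stock solution), THF, −78 → 0 °C; 7, −78 → 0 °C; evaporate; Me3OBF4 (1.05 equiv), CH2Cl2, 0 °C, Ar
Reagents that add atoms: trimethyloxonium tetrafluoroborate, C[O+](C)C.F[B-](F)(F)F
Why: Nucleophilic acyl substitution of the acid chloride by pentacarbonylchromate(2−) should give the acylchromate, whose anionic acyl oxygen is methylated by one equivalent of the oxonium salt in preference to the pyranone carbonyl (dianion route to Fischer carbene complexes), so that no metalated pyranone is ever generated.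

Step 6
Reactants: 12 chloroacetaldehyde dimethyl acetal
Product: 14 methoxyacetylene, via sodium methoxyacetylide 13 (not isolated)
Conditions: NaNH2 (3 equiv), liq. NH3, −33 °C; NH3 off; sat. aq. NaCl, −70 → 40 °C, distil into −78 °C trap; keep as cold THF solution
Reagents that add atoms: none
Why: Sodium amide should effect twofold elimination (methanol, then HCl) from the chloroacetal and hold the ynol ether as its acetylide until the cold aqueous quench releases the volatile alkyne (base-induced elimination route to alkoxyacetylenes).

Step 7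
Reactants: 11 pentacarbonyl{methoxy[5-methoxy-4-oxo-6-(2,3,4-trimethoxyphenyl)-4H-pyran-3-yl]methylidene}chromium; 14 methoxyacetylene
Product: 16 8-hydroxy-3,5,7,2',3',4'-hexamethoxyflavone, via tricarbonylchromium arene complex 15 (not isolated)
Conditions: 14 (3 equiv), THF (0.05 M), sealed tube, Ar, 50 °C; then air, MeCN, daylight, rt
Reagents that add atoms: none
Why: Proposed new method: thermal loss of one CO from 11 should let methoxyacetylene coordinate and insert into the Cr=C bond with its CH terminus bonding to the carbene carbon (C5–C6); the new methoxy-bearing carbene carbon then takes up a CO ligand (C7–C8) to give a chromium-bound dienylketene, and 6π-electrocyclisation of this ketene onto the pyranone ring CH (C8–C8a) followed by enolisation gives the 4-methoxyphenol as its Cr(CO)3 complex 15, which air releases. The closest known reaction type is the Dötz benzannulation of alkenyl(methoxy)carbene chromium complexes with terminal alkynes; new are the 4-pyranone C2=C3 bond in the alkenyl role and an ynol ether as the alkyne. Ring A is closed by the 6π-electrocyclic step, a six-membered carbocyclisation in which the ketene carbon becomes C8 and the pyranone CH becomes C8a. No stereocentre is formed. The step needs regiocontrol in the alkyne insertion, and both the small terminal CH and the nucleophilic β-carbon of the ynol ether direct that carbon to the electrophilic carbene carbon, so that OMe arrives at C7 beside the CO-derived C8; even a polar insertion before CO loss would give a dienyl(dimethoxy)carbene that should reach the same ketene on further heating. Ceric oxidants are avoided in the decomplexation because they would take the product on to the 5,8-quinone.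

Step 8
Reactants: 16 8-hydroxy-3,5,7,2',3',4'-hexamethoxyflavone
Product: 17 5,8-dihydroxy-3,7,2',3',4'-pentamethoxyflavone
Conditions: BCl3 (3 equiv, 1 M in CH2Cl2), CH2Cl2, −78 → 0 °C; aq. NaHCO3 work-up under N2
Reagents that add atoms: none
Why: Boron trichloride should bind the C4 carbonyl and the peri C5 oxygen in a six-membered chelate so that chloride removes only that methyl group (chelation-directed aryl methyl ether cleavage), the 3-OMe and the remaining aryl ethers reacting far more slowly at or below 0 °C.

Compound list
1 | methyl 4-methoxy-3-oxobutanoate (methyl 4-methoxyacetoacetate) | COCC(=O)CC(=O)OC | starting material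
2 | methyl 2-[(dimethylamino)methylidene]-4-methoxy-3-oxobutanoate (labile push–pull alkene, geometry not defined) | COCC(=O)C(=CN(C)C)C(=O)OC | intermediate
3 | 2,3,4-trimethoxybenzoyl chloride | COc1ccc(C(Cl)=O)c(OC)c1OC | starting material
4 | methyl 2-[(dimethylamino)methylidene]-4-methoxy-3,5-dioxo-5-(2,3,4-trimethoxyphenyl)pentanoate (enolisable at C4, centre lost on cyclisation; not isolated) | COC(=O)C(=CN(C)C)C(=O)C(OC)C(=O)c1ccc(OC)c(OC)c1OC | intermediate
5 | methyl 5-methoxy-4-oxo-6-(2,3,4-trimethoxyphenyl)-4H-pyran-3-carboxylate | COC(=O)c1coc(-c2ccc(OC)c(OC)c2OC)c(OC)c1=O | intermediate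
6 | 5-methoxy-4-oxo-6-(2,3,4-trimethoxyphenyl)-4H-pyran-3-carboxylic acid | OC(=O)c1coc(-c2ccc(OC)c(OC)c2OC)c(OC)c1=O | intermediate
7 | 5-methoxy-4-oxo-6-(2,3,4-trimethoxyphenyl)-4H-pyran-3-carbonyl chloride | ClC(=O)c1coc(-c2ccc(OC)c(OC)c2OC)c(OC)c1=O | intermediate
8 | chromium hexacarbonyl | O=C=[Cr](=C=O)(=C=O)(=C=O)(=C=O)=C=O | starting material
9 | disodium pentacarbonylchromate(2−) (not isolated) | [Na+].[Na+].O=C=[Cr-2](=C=O)(=C=O)(=C=O)=C=O | intermediate
10 | sodium pentacarbonyl[5-methoxy-4-oxo-6-(2,3,4-trimethoxyphenyl)-4H-pyran-3-carbonyl]chromate(1−) (not isolated) | [Na+].O=C(c1coc(-c2ccc(OC)c(OC)c2OC)c(OC)c1=O)[Cr-](=C=O)(=C=O)(=C=O)(=C=O)=C=O | intermediate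
11 | pentacarbonyl{methoxy[5-methoxy-4-oxo-6-(2,3,4-trimethoxyphenyl)-4H-pyran-3-yl]methylidene}chromium | COC(C1=COC(c2ccc(OC)c(OC)c2OC)=C(OC)C1=O)=[Cr](=C=O)(=C=O)(=C=O)(=C=O)=C=O | intermediate
12 | chloroacetaldehyde dimethyl acetal (2-chloro-1,1-dimethoxyethane) | COC(CCl)OC | starting material
13 | sodium methoxyacetylide (not isolated) | [Na+].[C-]#COC | intermediate
14 | methoxyacetylene (methoxyethyne) | COC#C | intermediate
15 | tricarbonyl[η6-(8-hydroxy-3,5,7,2',3',4'-hexamethoxyflavone)]chromium, Cr(CO)3 on ring A (π-bond not expressible, written as two parts; not isolated) | COc1ccc(-c2oc3c(O)c(OC)cc(OC)c3c(=O)c2OC)c(OC)c1OC.O=C=[Cr](=C=O)=C=O | intermediate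
16 | 8-hydroxy-3,5,7,2',3',4'-hexamethoxyflavone | COc1ccc(-c2oc3c(O)c(OC)cc(OC)c3c(=O)c2OC)c(OC)c1OC | intermediate
17 | 5,8-dihydroxy-3,7,2',3',4'-pentamethoxyflavone | COc1ccc(-c2oc3c(O)c(OC)cc(O)c3c(=O)c2OC)c(OC)c1OC | target

Total step count: 8. Longest linear sequence: 7 (steps 1, 2, 3, 4, 5, 7, 8); step 6 is a one-step side branch.

Steps most likely to fail

Step 7 (Proposed new method). The vinylcarbene may cyclise without CO insertion, or it may take up further ynol ether; the alkyne may polymerise; insertion may occur with the opposite orientation. Each of these is a loss of chemo- or regiocontrol in the annulation. The fallback uses known chemistry only, sets out from 3 and comes back at 17. Ring A is taken from a phloroglucinol-derived ketone and the C8 oxygen is added last. Purchased 1-(2-hydroxy-4,6-dimethoxyphenyl)-2-methoxyethan-1-one (COCC(=O)c1c(O)cc(OC)cc1OC) is converted into its dianion (LiHMDS, 3 equiv, THF, −78 °C) and C-acylated with 3 in a one-pot Baker–Venkataraman variant. This should give 1-(2-hydroxy-4,6-dimethoxyphenyl)-2-methoxy-3-(2,3,4-trimethoxyphenyl)propane-1,3-dione F1. H2SO4 in AcOH at 95 °C cyclodehydrates it to 3,5,7,2',3',4'-hexamethoxyflavone F2. AlCl3 in MeCN cleaves the peri methyl ether to 5-hydroxy-3,7,2',3',4'-pentamethoxyflavone F3. Elbs persulfate oxidation (K2S2O8, aq. KOH/pyridine, 15 °C) attacks para to the C5 phenoxide and gives potassium 5-hydroxy-3,7,2',3',4'-pentamethoxyflavon-8-yl sulfate F4. Hot dilute HCl with Na2SO3 hydrolyses this to 17.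

Step 5. The strongly reducing chromate dianion may transfer an electron to the electron-poor pyranone, or add to its ring CH, instead of undergoing clean acyl substitution. The fallback inverts the polarity (organolithium plus Cr(CO)6), sets out from 6 and comes back at 11. Iododecarboxylation of 6 (NIS, LiOAc, MeCN–H2O) at the carboxyl-bearing carbon should give 5-iodo-3-methoxy-2-(2,3,4-trimethoxyphenyl)-4H-pyran-4-one F5. Iodine–lithium exchange (t-BuLi, 2 equiv, THF/Et2O, −100 °C) gives 5-lithio-3-methoxy-2-(2,3,4-trimethoxyphenyl)-4H-pyran-4-one F6. F6 is transferred at once onto 8 in THF at −78 °C to form lithium pentacarbonyl[5-methoxy-4-oxo-6-(2,3,4-trimethoxyphenyl)-4H-pyran-3-carbonyl]chromate(1−) F7, and Me3OBF4 in CH2Cl2 then gives 11. The vinyllithium has to stay below about −90 °C so that it does not expel the ring oxygen.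

Step 8. The Lewis acid may also remove the 3-O-methyl group or the crowded 2'/3' aryl methyl groups, or leave the C5 ether partly intact, which would be a loss of site selectivity in ether cleavage. The fallback replaces Lewis-acid cleavage by a redox sequence, sets out from 16 and comes back at 17. PhI(OAc)2 in MeCN–H2O at 0 °C oxidises the 4-methoxyphenol with loss of methanol to 3,7-dimethoxy-2-(2,3,4-trimethoxyphenyl)-4H-chromene-4,5,8-trione F8. Aqueous Na2S2O4 in EtOAc then reduces the quinone to 17.

Further compounds
F1 | step 7 | 1-(2-hydroxy-4,6-dimethoxyphenyl)-2-methoxy-3-(2,3,4-trimethoxyphenyl)propane-1,3-dione (racemic, enolisable) | COC(C(=O)c1c(O)cc(OC)cc1OC)C(=O)c1ccc(OC)c(OC)c1OC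
F2 | step 7 | 3,5,7,2',3',4'-hexamethoxyflavone | COc1ccc(-c2oc3cc(OC)cc(OC)c3c(=O)c2OC)c(OC)c1OC
F3 | step 7 | 5-hydroxy-3,7,2',3',4'-pentamethoxyflavone | COc1ccc(-c2oc3cc(OC)cc(O)c3c(=O)c2OC)c(OC)c1OC
F4 | step 7 | potassium 5-hydroxy-3,7,2',3',4'-pentamethoxyflavon-8-yl sulfate | COc1ccc(-c2oc3c(OS(=O)(=O)[O-])c(OC)cc(O)c3c(=O)c2OC)c(OC)c1OC.[K+]
F5 | step 5 | 5-iodo-3-methoxy-2-(2,3,4-trimethoxyphenyl)-4H-pyran-4-one | COc1ccc(-c2occ(I)c(=O)c2OC)c(OC)c1OC
F6 | step 5 | 5-lithio-3-methoxy-2-(2,3,4-trimethoxyphenyl)-4H-pyran-4-one | [Li]c1coc(-c2ccc(OC)c(OC)c2OC)c(OC)c1=O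
F7 | step 5 | lithium pentacarbonyl[5-methoxy-4-oxo-6-(2,3,4-trimethoxyphenyl)-4H-pyran-3-carbonyl]chromate(1−) | [Li+].O=C(c1coc(-c2ccc(OC)c(OC)c2OC)c(OC)c1=O)[Cr-](=C=O)(=C=O)(=C=O)(=C=O)=C=O
F8 | step 8 | 3,7-dimethoxy-2-(2,3,4-trimethoxyphenyl)-4H-chromene-4,5,8-trione | O=C1C=C(OC)C(=O)C2=C1C(=O)C(OC)=C(c1ccc(OC)c(OC)c1OC)O2
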